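Delta stops with a leftover: at its last reading, 6.00 min, 65.1% of its substrate stands beside 30.6% double product. We ask what the new flasks must end as, then how fast they get there.

| flask | substrate | reagent | temperature | remark | time |
|---|---|---|---|---|---|
| delta | 0.50 mM | 0.33 mM | 64 °C | run made earlier |  |
| zeta | 0.50 mM | 1.3 mM | 73 °C | run made earlier |  |
| alpha | 1 mM | 0.65 mM | 64 °C | run made earlier |  |
| grey | 0.50 mM | 0.650 mM | 60 °C |  | 6.0 min |
| blue | 0.50 mM | 0.650 mM | 68 °C |  | 6.0 min |
| ochre | 0.50 mM | 0.650 mM | 76 °C |  | 6.0 min |

| run | time / min | other mono adduct / % | substrate / % | double product / % | single product / % |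
|---|---|---|---|---|---|
| delta | 0.500 | 4.3 | 57.9 | 11.6 | 25.6 |
| delta | 1.50 | 4.3 | 60.2 | 19.5 | 15.2 |
| delta | 3.00 | 4.8 | 62.1 | 24.7 | 9.2 |
| delta | 4.00 | 6.2 | 65.2 | 26.9 | 5.1 |
| delta | 6.00 | 6.8 | 65.1 | 30.6 | 0.7 |
| zeta | 0.667 | 1.3 | 6.6 | 79.3 | 12.4 |
| zeta | 1.33 | 0.2 | 2.5 | 92.7 | 4.7 |
| zeta | 2.00 | 1.6 | 2.0 | 97.6 | 1.7 |
| zeta | 2.50 | 0.2 | 1.1 | 96.6 | 0.7 |
| zeta | 3.00 | 0 | 0 | 97.0 | 1.3 |
| alpha | 0.500 | 7.0 | 55.3 | 13.0 | 25.9 |
| alpha | 0.833 | 5.9 | 55.6 | 18.6 | 22.4 |
| alpha | 1.50 | 6.9 | 60.0 | 22.1 | 14.2 |
| alpha | 3.00 | 6.0 | 61.4 | 26.3 | 5.6 |
| alpha | 6.00 | 4.0 | 63.1 | 28.1 | 0.8 |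

(standard deviation of a reading: 1 percentage point)

- amounts and yields of by-product count crystals too
- given per volume of solution although it is solid: crystals
- steps that have been proposed: substrate + reagent <-> single product + by-product; substrate + reagent -> other mono adduct + by-product; reagent + single product -> double product + by-product; reagent + other mono adduct -> double product + by-product; crystals <-> by-product

- which of these there is most of at the end, counted by the substrate in it, grey (substrate / double product / single product / other mono adduct)
- which of these there is most of at the end, counted by the substrate in it, blue (substrate / double product / single product / other mono adduct)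
- which of these there is most of at the end, counted by the substrate in it, ochre (substrate / double product / single product / other mono adduct)
- final amount of the leader among these, as a percentage of the substrate charged, in grey
- final amount of the leader among these, as a percentage of the substrate charged, in blue
- final amount of the leader among these, as a percentage of the substrate charged, in ochre

Let a and b be the charges of substrate and reagent. Single product and other mono adduct each cost one reagent and double product costs two, while the way back from single product returns its reagent. We therefore carry the reagent ceiling C = b/(2a), the share of substrate that stands as double product if the reagent charged ends there: 65.0% for grey, blue and ochre. Below 100%, reagent is the limiting reagent. In delta, C less half its other mono adduct gives 29.6%, against 30.6% read. In zeta, C is 130%, and double product reads 97.0%.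

First comes the attack on substrate: by 0.500 min delta's substrate already reads 57.9%, and later readings stand higher. Next, single product drains in delta, with a decay time read from that run of 2.17 min, longer than that first 0.500 min, leaving substrate and double product with some other mono adduct. Taking that time over from delta, 6.0 min is 2.76 such times, so we expect grey, blue and ochre to come close to the ceiling. The last readings of other mono adduct in delta and alpha average 5.40%, so our own figure is 62.3%, a little lower in colder grey if single product remains.

The forecast names double product as leader in grey, blue and ochre, at 60.5% (55% to 65%), 62% (57% to 66%) and 62.5% (57% to 67%), on the ground that “Reagent should run out again”.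

The flasks end with double product leading, at 59.6% in grey, 62.4% in blue and 63.4% in ochre, each inside its range.

    substrate + reagent ⇌ single product + by-product (K = 0.950, k = 110 M⁻¹ s⁻¹, Ea = 54.0 kJ mol⁻¹, ΔH = −35.0 kJ mol⁻¹)
    substrate + reagent → other mono adduct + by-product (k = 36.6 M⁻¹ s⁻¹, Ea = 39.0 kJ mol⁻¹)
    reagent + single product → double product + by-product (k = 38.3 M⁻¹ s⁻¹, Ea = 48.0 kJ mol⁻¹)
    reagent + other mono adduct → double product + by-product (k = 389 M⁻¹ s⁻¹, Ea = 49.0 kJ mol⁻¹)
    crystals ⇌ by-product, rate k5*(cs5 - [by-product]) while solid is left; crystals form when [by-product] > cs5 (solubility = 0.130 mM, k = 8.07 s⁻¹)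
    (constants at 60 °C)

Ochre holds 2.70% other mono adduct and 0.185% single product, and C less half of these is 63.6%. A neighbour of ochre is charged with 1.2 mM of substrate and the same reagent, so C falls to 27.1%. Less half its 5.32% other mono adduct, that gives 24.4%. In that neighbour the leader is substrate, at 70.2%, and double product stands at 24.4%.

Readings and results come from a simulation with constants of no real substance; the scatter is artificial.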